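A direct plan would benzylate 2,4,6-trihydroxybenzoic acid A1 to the hydroxy ester A2, turn its last phenol into the aryl triflate A3 and exchange the triflate for pentyl to give the pentylarene A4.
Saponification of A4 would give the acid A5; hydrogenolysis of A4 to olivetolic acid A6 and renewed benzylation would give the diol ester A7.
A5 would acylate the 4-OH of A7 to give the depside A8, which would be O-methylated to the methyl ether A9 and debenzylated to the target.
Its weakest steps would be: (a) the triflate-to-pentyl exchange on A3, an sp2–sp3 coupling beside an ester on an electron-rich ring without close precedent, where reduction or hydrolysis of the triflate would compete;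
(b) the benzylation, debenzylation and renewed benzylation that lead to A5 and A7, steps that add no skeletal bond and only tell apart the hydroxyls of two identical rings;
(c) the base-mediated methylation of the chelated, hindered 2-OH of A8, where on the most valuable intermediate a phenoxide beside two esters would invite acyl migration and cleavage of the depside.

**Plan of the new route**
The retrosynthesis leaves the depside ester alone and cuts ring A: its C1–C2 and C5–C6 bonds (Diels–Alder/retro-Diels–Alder), then the ester C–O bond of a plain aryl oct-2-ynoate. Ring B is cut at C1–C6 (aldol) and unfolds to a 4-methoxy-2-pyrone plus a hexanoyl unit.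
Ring B therefore arises first, by folding of a pyrone-masked tetraketide; ring A arises last, on the ester that is already in place.
Enabling feature: in ring A the carboxyl-bearing C1 and the pentyl-bearing C6 are neighbours (the C≡C of oct-2-ynoate) and the oxygens on C2 and C4 are 1,3-related (a 1,3-bis(silyloxy)diene); the ester polarises the alkyne so that only the wanted orientation results.
The pentyl chains come in with the hexanoyl and octynoyl units (no cross-coupling), the OMe is bought with the pyrone (no late methylation), and the hydroxyls of ring A are born as silyl ethers lost on work-up (the benzyl ester is the only protecting group).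

Key step: step 5

Remark: the target is achiral, so no stereocentre has to be set; locants in rings A and B count from the carboxyl-bearing carbon as C1, and 1, 2, 4, 7, 8, 11 and 12 are taken as purchased.

**Step 1**
Reactants: 1 4-methoxy-6-methyl-2H-pyran-2-one; 2 N-methoxy-N-methylhexanamide
Product: 3 4-methoxy-6-(2-oxoheptyl)-2H-pyran-2-one
Conditions: LiN(i-Pr)2 (1.1 equiv), THF, −78 °C; then 2 (1.05 equiv), −78 °C to 0 °C; aq. NH4Cl
Reagents that add atoms: N-methoxy-N-methylhexanamide, CCCCCC(=O)N(C)OC
Why: Vinylogous Claisen-type C-acylation (Weinreb ketone synthesis), in which LiN(i-Pr)2 removes a proton from the 6-methyl group, the extended lithium dienolate adds to the amide, and the chelated tetrahedral adduct releases the more acidic ketone 3 only on quench, so that neither proton transfer nor a second addition should interfere.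

**Step 2**
Reactants: 3 4-methoxy-6-(2-oxoheptyl)-2H-pyran-2-one; 4 benzyl alcohol
Product: 6 benzyl 4-hydroxy-2-methoxy-6-pentylbenzoate, via open-chain methoxy enoate 5 (not isolated)
Conditions: 4 (10 equiv), KOt-Bu (3 equiv), THF, 0 °C to 40 °C; then 1 M HCl, 0 °C
Reagents that add atoms: benzyl alcohol, OCc1ccccc1
Why: Biogenetic-type pyrone-to-resorcylate conversion (lactone alcoholysis, then intramolecular aldol condensation), in which benzyloxide opens the lactone carbonyl to enoate 5 with the ester and the C4 methylene held cis by the former ring, the extended enolate closes C2 onto the C7 ketone and loss of water aromatises, so that the bought methyl enol ether becomes the 2-OMe, the former ring oxygen becomes the free 4-OH, and the potassium counter-ion (no chelating magnesium) should favour this aldol over a Claisen closure to an acylphloroglucinol.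

**Step 3**
Reactants: 6 benzyl 4-hydroxy-2-methoxy-6-pentylbenzoate; 7 oct-2-ynoic acid; 8 N,N'-dicyclohexylcarbodiimide
Product: 10 benzyl 2-methoxy-4-(oct-2-ynoyloxy)-6-pentylbenzoate, via O-acylisourea 9 (not isolated)
Conditions: 7 (1.2 equiv), 8 (1.2 equiv), DMAP (5 mol%), CH2Cl2, 0 °C to rt
Reagents that add atoms: oct-2-ynoic acid, CCCCCC#CC(=O)O
Why: Steglich esterification, in which the only nucleophile of 6 is one unhindered and fairly acidic phenol and the acid is a slim linear acyl donor, so the ester C–O bond of the depside is made before any ortho substituent or free hydroxyl of ring A exists.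

**Step 4**
Reactants: 11 5,5-dimethylcyclohexane-1,3-dione (dimedone); 12 trimethylsilyl trifluoromethanesulfonate
Product: 14 5,5-dimethyl-1,3-bis(trimethylsilyloxy)cyclohexa-1,3-diene, via monosilyl enone 13 (not isolated)
Conditions: 12 (2.2 equiv), Et3N (3 equiv), Et2O, 0 °C to rt; hexane extraction, used directly
Reagents that add atoms: trimethylsilyl trifluoromethanesulfonate, C[Si](C)(C)OS(=O)(=O)C(F)(F)F
Why: Double enol silylation of a cyclic 1,3-dione, in which O-silylation to enone 13 is followed by silylation of the second carbonyl oxygen with loss of a ring proton, and because 11 is symmetric either deprotonation (C4 or C6) gives the same s-cis-locked 1,3-bis(silyloxy)diene.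

**Step 5**
Reactants: 10 benzyl 2-methoxy-4-(oct-2-ynoyloxy)-6-pentylbenzoate; 14 5,5-dimethyl-1,3-bis(trimethylsilyloxy)cyclohexa-1,3-diene
Product: 17 benzyl 4-[(2,4-dihydroxy-6-pentylbenzoyl)oxy]-2-methoxy-6-pentylbenzoate, via bicyclo[2.2.2]octadiene cycloadduct 15 (not isolated), via bis(trimethylsilyl) ether 16 (not isolated)
Conditions: 14 (3 equiv), toluene, 145 °C, sealed tube; then 1 M HCl, THF, rt
Reagents that add atoms: 5,5-dimethyl-1,3-bis(trimethylsilyloxy)cyclohexa-1,3-diene, C[Si](C)(C)OC1=CC(O[Si](C)(C)C)=CC(C)(C)C1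
Why: Thermal Diels–Alder reaction of normal electron demand between the s-cis-locked, electron-rich diene 14 and the aryl ynoate 10 should give the bicyclo[2.2.2]octadiene 15, which at the same temperature undergoes retro-Diels–Alder loss of 2-methylpropene (Alder–Rickert reaction) to the aromatic bis-silyl ether 16, and dilute acid then frees both phenols to give 17. The closest known reaction type is the Alder–Rickert benzannulation of alk-2-ynoate esters, macrocyclic ones included, with 1,3-bis(silyloxy)cyclohexa-1,3-dienes to 2,4-dihydroxy-6-alkylbenzoates. Ring A is closed by an intermolecular [4+2] cycloaddition that forms its C1–C2 and C5–C6 bonds at once, and it becomes aromatic in the cycloreversion that removes the CMe2–CH2 bridge. The two bridgehead stereocentres of 15 (racemic) are erased in that cycloreversion, so no stereocontrol is needed. The step needs one regiochemistry: the unsubstituted diene terminus C4, to which both silyloxy groups push electron density, must bond to the pentyl-bearing β-carbon of the ynoate and the silyloxy-bearing C1 to the α-carbon, which the polarisation of the alkyne by the ester secures and which places the hydroxyls on C2 and C4 of ring A. The benzyl ester, the aryl ester and the methyl ether of 10 are inert to the neutral thermal conditions, and the aryl ester should make the alkyne a better dienophile than an alkyl ynoate.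

**Step 6**
Reactants: 17 benzyl 4-[(2,4-dihydroxy-6-pentylbenzoyl)oxy]-2-methoxy-6-pentylbenzoate
Product: 18 4-[(2,4-dihydroxy-6-pentylbenzoyl)oxy]-2-methoxy-6-pentylbenzoic acid
Conditions: H2 (1 atm), Pd/C (10 wt% Pd), EtOAc, rt
Reagents that add atoms: none
Why: Catalytic hydrogenolysis of the benzyl ester under neutral conditions, to which the aryl ester, the aryl methyl ether and the phenols are inert, and the alkyne is gone since step 5, so no other reducible group remains.

**Compound list**
1 | 4-methoxy-6-methyl-2H-pyran-2-one | COC1=CC(=O)OC(C)=C1 | starting material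
2 | N-methoxy-N-methylhexanamide | CCCCCC(=O)N(C)OC | starting material
3 | 4-methoxy-6-(2-oxoheptyl)-2H-pyran-2-one | CCCCCC(=O)CC1=CC(OC)=CC(=O)O1 | intermediate
4 | benzyl alcohol | OCc1ccccc1 | starting material
5 | benzyl (2E)-3-methoxy-5,7-dioxododec-2-enoate (not isolated) | CCCCCC(=O)CC(=O)C/C(OC)=C\C(=O)OCc1ccccc1 | intermediate
6 | benzyl 4-hydroxy-2-methoxy-6-pentylbenzoate | CCCCCc1cc(O)cc(OC)c1C(=O)OCc1ccccc1 | intermediate
7 | oct-2-ynoic acid | CCCCCC#CC(=O)O | starting material
8 | N,N'-dicyclohexylcarbodiimide | C(=NC1CCCCC1)=NC1CCCCC1 | starting material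
9 | N,N'-dicyclohexyl-O-(oct-2-ynoyl)isourea (not isolated) | CCCCCC#CC(=O)OC(=NC1CCCCC1)NC1CCCCC1 | intermediate
10 | benzyl 2-methoxy-4-(oct-2-ynoyloxy)-6-pentylbenzoate | CCCCCC#CC(=O)Oc1cc(CCCCC)c(C(=O)OCc2ccccc2)c(OC)c1 | intermediate
11 | 5,5-dimethylcyclohexane-1,3-dione (dimedone) | CC1(C)CC(=O)CC(=O)C1 | starting material
12 | trimethylsilyl trifluoromethanesulfonate | C[Si](C)(C)OS(=O)(=O)C(F)(F)F | starting material
13 | 5,5-dimethyl-3-(trimethylsilyloxy)cyclohex-2-en-1-one (not isolated) | CC1(C)CC(=O)C=C(O[Si](C)(C)C)C1 | intermediate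
14 | 5,5-dimethyl-1,3-bis(trimethylsilyloxy)cyclohexa-1,3-diene | C[Si](C)(C)OC1=CC(O[Si](C)(C)C)=CC(C)(C)C1 | intermediate
15 | benzyl 4-({[8,8-dimethyl-3-pentyl-1,5-bis(trimethylsilyloxy)bicyclo[2.2.2]octa-2,5-dien-2-yl]carbonyl}oxy)-2-methoxy-6-pentylbenzoate (racemic, not isolated) | CCCCCC1=C(C(=O)Oc2cc(CCCCC)c(C(=O)OCc3ccccc3)c(OC)c2)C2(O[Si](C)(C)C)C=C(O[Si](C)(C)C)C1C(C)(C)C2 | intermediate
16 | benzyl 4-{[2,4-bis(trimethylsilyloxy)-6-pentylbenzoyl]oxy}-2-methoxy-6-pentylbenzoate (not isolated) | CCCCCc1cc(O[Si](C)(C)C)cc(O[Si](C)(C)C)c1C(=O)Oc1cc(CCCCC)c(C(=O)OCc2ccccc2)c(OC)c1 | intermediate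
17 | benzyl 4-[(2,4-dihydroxy-6-pentylbenzoyl)oxy]-2-methoxy-6-pentylbenzoate | CCCCCc1cc(O)cc(O)c1C(=O)Oc1cc(CCCCC)c(C(=O)OCc2ccccc2)c(OC)c1 | intermediate
18 | 4-[(2,4-dihydroxy-6-pentylbenzoyl)oxy]-2-methoxy-6-pentylbenzoic acid (achiral) | CCCCCc1cc(O)cc(O)c1C(=O)Oc1cc(CCCCC)c(C(=O)O)c(OC)c1 | target

**Count**
Total steps: 6. Longest linear sequence: 5 (steps 1, 2, 3, 5, 6); step 4 is a one-step side branch.

**Steps most likely to fail**

1. Step 5. The β-alkyl ynoate may be a sluggish dienophile, so that thermal decomposition or protodesilylation of the diene, or conjugate addition without ring closure, could overtake the benzannulation. Fallback (sets out from 6, returns at 17): ring A would instead be folded from a dioxinone-masked tetraketide. Bought 2,2,6-trimethyl-4H-1,3-dioxin-4-one would be C-acetylated (LiN(SiMe3)2, THF, −78 °C; acetyl chloride) to 2,2-dimethyl-6-(2-oxopropyl)-4H-1,3-dioxin-4-one F1. The dianion of F1 (LiN(i-Pr)2, 2.2 equiv, THF, −78 °C) would be acylated at its terminal carbon by amide 2 to give 6-(2,4-dioxononyl)-2,2-dimethyl-4H-1,3-dioxin-4-one F2. Heating F2 with phenol 6 in toluene at 110 °C would expel acetone and form the acylketene dodec-1-ene-1,3,5,7-tetrone F3, which the phenol would capture as benzyl 2-methoxy-6-pentyl-4-[(3,5,7-trioxododecanoyl)oxy]benzoate F4. Et3N in CH2Cl2, then HCl, would close C2 of the chain onto the C7 ketone (aldol condensation) and dehydrate to 17.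

2. Step 2. The open chain could close the other way (Claisen attack of C6 on the ester), benzyloxide could exchange with the methoxy group at the enol ether carbon, or the β-diketone could be cleaved by alkoxide. Fallback (sets out from 7, returns at 6): ring B would be made by the same kind of benzannulation as ring A. Acid 7 would be esterified (BnBr, K2CO3, DMF, rt) to benzyl oct-2-ynoate F5. Bought 3-methoxy-5,5-dimethylcyclohex-2-en-1-one would be converted (LiN(i-Pr)2, Me3SiCl, THF, −78 °C) into 1-methoxy-5,5-dimethyl-3-(trimethylsilyloxy)cyclohexa-1,3-diene F6. Heating F5 with F6 (toluene, 145 °C) would give benzyl 1-methoxy-8,8-dimethyl-3-pentyl-5-(trimethylsilyloxy)bicyclo[2.2.2]octa-2,5-diene-2-carboxylate F7 (racemic), which would lose 2-methylpropene to benzyl 2-methoxy-6-pentyl-4-(trimethylsilyloxy)benzoate F8. Dilute HCl in THF would then give 6. The methoxy-bearing diene terminus would bond to the α-carbon of the ynoate, so the OMe would end ortho to the ester.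

3. Step 1. The acylation could stall through competing deprotonation at C3 of the pyrone, proton transfer between dienolate and adduct, or slow addition of the stabilised dienolate to the amide. Fallback (sets out from 1, returns at 3): the same lithium dienolate would be added to hexanal, a far better electrophile, to give 6-(2-hydroxyheptyl)-4-methoxy-2H-pyran-2-one F9 (racemic), and the alcohol would be oxidised with Dess–Martin periodinane (CH2Cl2, rt) to 3.

**Further compounds**
F1 | step 5 | 2,2-dimethyl-6-(2-oxopropyl)-4H-1,3-dioxin-4-one | CC(=O)CC1=CC(=O)OC(C)(C)O1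
F2 | step 5 | 6-(2,4-dioxononyl)-2,2-dimethyl-4H-1,3-dioxin-4-one | CCCCCC(=O)CC(=O)CC1=CC(=O)OC(C)(C)O1
F3 | step 5 | dodec-1-ene-1,3,5,7-tetrone | CCCCCC(=O)CC(=O)CC(=O)C=C=O
F4 | step 5 | benzyl 2-methoxy-6-pentyl-4-[(3,5,7-trioxododecanoyl)oxy]benzoate | CCCCCC(=O)CC(=O)CC(=O)CC(=O)Oc1cc(CCCCC)c(C(=O)OCc2ccccc2)c(OC)c1
F5 | step 2 | benzyl oct-2-ynoate | CCCCCC#CC(=O)OCc1ccccc1
F6 | step 2 | 1-methoxy-5,5-dimethyl-3-(trimethylsilyloxy)cyclohexa-1,3-diene | COC1=CC(O[Si](C)(C)C)=CC(C)(C)C1
F7 | step 2 | benzyl 1-methoxy-8,8-dimethyl-3-pentyl-5-(trimethylsilyloxy)bicyclo[2.2.2]octa-2,5-diene-2-carboxylate (racemic) | CCCCCC1=C(C(=O)OCc2ccccc2)C2(OC)C=C(O[Si](C)(C)C)C1C(C)(C)C2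
F8 | step 2 | benzyl 2-methoxy-6-pentyl-4-(trimethylsilyloxy)benzoate | CCCCCc1cc(O[Si](C)(C)C)cc(OC)c1C(=O)OCc1ccccc1
F9 | step 1 | 6-(2-hydroxyheptyl)-4-methoxy-2H-pyran-2-one (racemic) | CCCCCC(O)CC1=CC(OC)=CC(=O)O1
A1 | direct plan | 2,4,6-trihydroxybenzoic acid | OC(=O)c1c(O)cc(O)cc1O
A2 | direct plan | benzyl 2,4-bis(benzyloxy)-6-hydroxybenzoate | O=C(OCc1ccccc1)c1c(O)cc(OCc2ccccc2)cc1OCc1ccccc1
A3 | direct plan | benzyl 2,4-bis(benzyloxy)-6-{[(trifluoromethyl)sulfonyl]oxy}benzoate | O=C(OCc1ccccc1)c1c(OS(=O)(=O)C(F)(F)F)cc(OCc2ccccc2)cc1OCc1ccccc1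
A4 | direct plan | benzyl 2,4-bis(benzyloxy)-6-pentylbenzoate | CCCCCc1cc(OCc2ccccc2)cc(OCc2ccccc2)c1C(=O)OCc1ccccc1
A5 | direct plan | 2,4-bis(benzyloxy)-6-pentylbenzoic acid | CCCCCc1cc(OCc2ccccc2)cc(OCc2ccccc2)c1C(=O)O
A6 | direct plan | 2,4-dihydroxy-6-pentylbenzoic acid (olivetolic acid) | CCCCCc1cc(O)cc(O)c1C(=O)O
A7 | direct plan | benzyl 2,4-dihydroxy-6-pentylbenzoate | CCCCCc1cc(O)cc(O)c1C(=O)OCc1ccccc1
A8 | direct plan | benzyl 4-{[2,4-bis(benzyloxy)-6-pentylbenzoyl]oxy}-2-hydroxy-6-pentylbenzoate | CCCCCc1cc(OCc2ccccc2)cc(OCc2ccccc2)c1C(=O)Oc1cc(O)c(C(=O)OCc2ccccc2)c(CCCCC)c1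
A9 | direct plan | benzyl 4-{[2,4-bis(benzyloxy)-6-pentylbenzoyl]oxy}-2-methoxy-6-pentylbenzoate | CCCCCc1cc(OCc2ccccc2)cc(OCc2ccccc2)c1C(=O)Oc1cc(OC)c(C(=O)OCc2ccccc2)c(CCCCC)c1
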